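**Retrosynthetic overview**
1. Feature: in ring A the free C5 hydroxyl and the C8 methoxy group are para to each other (a C5/C8 hydroquinone monomethyl ether). The C8–O bond is therefore traced back to the C8–H of a 5-hydroxy-6,7-dimethoxyflavone.
2. Target ⇒ (pivalate methanolysis, reductive aromatisation) 8,8-dimethoxy-5-oxo para-quinone monoketal ⇒ (anodic oxidation in methanol, two C8–O bonds) cirsiliol 3',4'-dipivalate.
3. Cirsiliol dipivalate ⇒ cirsiliol ⇒ 5,6,7-trimethoxy-3',4'-bis(benzyloxy)flavone. BCl3 frees C5–OH and the ring B catechol, and PivCl then masks the catechol only.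
4. Rings A and B are purchased. Ring C is the only ring formed, by Claisen–Schmidt condensation followed by I2/DMSO oxidative cyclisation (O1–C2 bond) of a 2'-hydroxychalcone.

Key step: step 6

Remark: the target has no stereocentre. The only stereo-element in the route is the E alkene of chalcone 4. Flavanone 5 is racemic and its C2 centre is erased in the same step.
Remark: compound 10 is passed through as a transient in step 6 and is isolated in step 7. It keeps one number.
Assumption: the ring A phenol of 9 is taken to oxidise at a clearly lower potential than the bis-pivalate ring B. Cyclic voltammetry should confirm this before the preparative run.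

**Step 1**
Reactants: 1 3,4,5-trimethoxyphenol
Product: 2 1-(6-hydroxy-2,3,4-trimethoxyphenyl)ethan-1-one
Conditions: AcOH, BF3·OEt2 (3 equiv), 85 °C; then H2O
Reagents that add atoms: acetic acid, CC(=O)O
Why: BF3-promoted Friedel–Crafts acylation can enter only the two equivalent free positions ortho to the phenol, and the chelated ortho-hydroxy ketone resists a second acylation.

**Step 2**
Reactants: 2 1-(6-hydroxy-2,3,4-trimethoxyphenyl)ethan-1-one; 3 3,4-bis(benzyloxy)benzaldehyde
Product: 4 (E)-3-[3,4-bis(benzyloxy)phenyl]-1-(6-hydroxy-2,3,4-trimethoxyphenyl)prop-2-en-1-one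
Conditions: KOH (10 equiv, 50% aq), EtOH/THF, rt; then 1 M HCl
Reagents that add atoms: none
Why: Claisen–Schmidt condensation, in which the methyl ketone enolate adds to the non-enolisable aldehyde and E1cB dehydration gives the thermodynamically preferred E enone.

**Step 3**
Reactants: 4 (E)-2'-hydroxychalcone
Product: 6 2-[3,4-bis(benzyloxy)phenyl]-5,6,7-trimethoxy-4H-chromen-4-one, via racemic flavanone 5 (not isolated)
Conditions: I2 (10 mol %), DMSO, 130 °C
Reagents that add atoms: none
Why: I2/DMSO oxidative cyclisation of a 2'-hydroxychalcone, in which oxa-Michael addition of the phenol closes ring C to flavanone 5, iodine dehydrogenates C2–C3 by alpha-iodination and HI loss, and DMSO reoxidises the HI.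

**Step 4**
Reactants: 6 2-[3,4-bis(benzyloxy)phenyl]-5,6,7-trimethoxy-4H-chromen-4-one
Product: 7 cirsiliol, 2-(3,4-dihydroxyphenyl)-5-hydroxy-6,7-dimethoxy-4H-chromen-4-one
Conditions: BCl3 (6 equiv), pentamethylbenzene (6 equiv), CH2Cl2, −78 → 0 °C; then 1 M HCl
Reagents that add atoms: none
Why: Lewis-acid ether cleavage with a cation scavenger, in which BCl3 bound to the C4 carbonyl cleaves only the peri C5 methyl ether through a six-membered chelate and ionises the aryl benzyl ethers, pentamethylbenzene traps the benzyl cations, and the unchelated C6 and C7 methyl ethers should persist at or below 0 °C.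

**Step 5**
Reactants: 7 cirsiliol; 8 pivaloyl chloride
Product: 9 cirsiliol 3',4'-dipivalate, 4-(5-hydroxy-6,7-dimethoxy-4-oxo-4H-chromen-2-yl)-1,2-phenylene bis(2,2-dimethylpropanoate)
Conditions: PivCl (2.1 equiv), Et3N (2.5 equiv), THF/DMF 4:1, 0 °C → rt
Reagents that add atoms: pivaloyl chloride (8), CC(C)(C)C(Cl)=O
Why: Chemoselective O-acylation, because the C5 hydroxyl is hydrogen-bonded to C4=O and flanked by the C6 methoxy group, so the bulky acyl chloride without an acyl-transfer catalyst should esterify only the two ring B hydroxyls.

**Step 6**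
Reactants: 9 cirsiliol 3',4'-dipivalate
Product: 11 6,7,8,8-tetramethoxy-5-oxo para-quinone monoketal of the dipivalate, via sideritiflavone 3',4'-dipivalate 10 (not isolated)
Conditions: reticulated vitreous carbon anode, Pt wire cathode, undivided cell, constant current, 4.2–4.5 F/mol, Et4NOTs (0.1 M), 2,6-lutidine (2 equiv), MeOH/CH2Cl2 4:1, 0 °C; crude product taken on at once
Reagents that add atoms: methanol, CO
Why: Proposed new method: the hydrogen-bonded C5 phenol on the tetraoxygenated ring A is the most easily oxidised site of 9, and loss of two electrons and one proton at the carbon anode should give a phenoxonium ion that methanol captures at C8, the only C–H carbon of ring A and para to the C5 oxygen, so that loss of the C8 proton delivers the 8-methoxyphenol 10. As a hydroquinone monoether 10 oxidises at a lower potential than 9, so a second two-electron oxidation and a second methanol capture at the now methoxy-stabilised C8 follow directly and give the cross-conjugated 8,8-dimethoxy-5-oxo dienone 11, four faradays per mole being consumed while lutidinium is reduced to hydrogen at the cathode. The closest known reaction type is the anodic oxidation of phenols and 4-methoxyphenols in methanol to para-quinone monoketals, which has not been shown on a chelated 5-hydroxyflavone. Two C8–O bonds are formed, no ring is closed and no stereocentre arises, because C8 of 11 carries two identical methoxy groups. Selectivity between the rings is secured by the two pivalate esters, which raise the oxidation potential of ring B well above that of ring A, and by the electron-poor C2=C3–C4=O unit of ring C, which is not oxidised at this potential. Selectivity within ring A, C8 against ipso capture at the methoxylated C6, is secured only in part by the substrate: capture at C8 alone is made irreversible by proton loss, while a C6 adduct is an ortho-quinone monoketal that the zinc reduction of step 7 would return to 9 (first stage) or convert into 10 (second stage), so that no wrong regioisomer can be carried forward.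

**Step 7**
Reactants: 11 6,7,8,8-tetramethoxy-5-oxo para-quinone monoketal of the dipivalate
Product: 10 sideritiflavone 3',4'-dipivalate, 4-(5-hydroxy-6,7,8-trimethoxy-4-oxo-4H-chromen-2-yl)-1,2-phenylene bis(2,2-dimethylpropanoate), now isolated
Conditions: Zn dust (5 equiv), anhydrous AcOH/THF 1:4, 0 °C
Reagents that add atoms: none
Why: Reductive aromatisation of a quinone monoketal, in which zinc passes two electrons into the C5 dienone, protonation and loss of one C8 methoxy group as methanol restore aromatic ring A with free C5–OH and C8–OMe, and the pivalates and the pyranone should tolerate brief contact at 0 °C.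

**Step 8**
Reactants: 10 sideritiflavone 3',4'-dipivalate
Product: 12 sideritiflavone, 2-(3,4-dihydroxyphenyl)-5-hydroxy-6,7,8-trimethoxy-4H-chromen-4-one
Conditions: K2CO3 (3 equiv), degassed MeOH, Ar, 0 °C → rt; then 1 M HCl
Reagents that add atoms: none
Why: Base-mediated transesterification (methanolysis) of the activated aryl esters frees the catechol, the methyl ethers and ring C are inert to these conditions, and exclusion of oxygen protects the catecholate until acidification.

**Compound list**
1 | 3,4,5-trimethoxyphenol | COc1cc(O)cc(OC)c1OC | starting material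
2 | 1-(6-hydroxy-2,3,4-trimethoxyphenyl)ethan-1-one | CC(=O)c1c(O)cc(OC)c(OC)c1OC | intermediate
3 | 3,4-bis(benzyloxy)benzaldehyde | O=Cc1ccc(OCc2ccccc2)c(OCc2ccccc2)c1 | starting material
4 | (E)-3-[3,4-bis(benzyloxy)phenyl]-1-(6-hydroxy-2,3,4-trimethoxyphenyl)prop-2-en-1-one | COc1cc(O)c(C(=O)/C=C/c2ccc(OCc3ccccc3)c(OCc3ccccc3)c2)c(OC)c1OC | intermediate
5 | racemic 2-[3,4-bis(benzyloxy)phenyl]-5,6,7-trimethoxychroman-4-one (not isolated) | COc1cc2c(c(OC)c1OC)C(=O)CC(c1ccc(OCc3ccccc3)c(OCc3ccccc3)c1)O2 | intermediate
6 | 2-[3,4-bis(benzyloxy)phenyl]-5,6,7-trimethoxy-4H-chromen-4-one | COc1cc2oc(-c3ccc(OCc4ccccc4)c(OCc4ccccc4)c3)cc(=O)c2c(OC)c1OC | intermediate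
7 | cirsiliol | COc1cc2oc(-c3ccc(O)c(O)c3)cc(=O)c2c(O)c1OC | intermediate
8 | pivaloyl chloride | CC(C)(C)C(Cl)=O | starting material
9 | cirsiliol 3',4'-dipivalate | COc1cc2oc(-c3ccc(OC(=O)C(C)(C)C)c(OC(=O)C(C)(C)C)c3)cc(=O)c2c(O)c1OC | intermediate
10 | sideritiflavone 3',4'-dipivalate | COc1c(OC)c(O)c2c(=O)cc(-c3ccc(OC(=O)C(C)(C)C)c(OC(=O)C(C)(C)C)c3)oc2c1OC | intermediate
11 | 4-(6,7,8,8-tetramethoxy-4,5-dioxo-5,8-dihydro-4H-chromen-2-yl)-1,2-phenylene bis(2,2-dimethylpropanoate) | COC1=C(OC)C(OC)(OC)C2=C(C1=O)C(=O)C=C(c1ccc(OC(=O)C(C)(C)C)c(OC(=O)C(C)(C)C)c1)O2 | intermediate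
12 | sideritiflavone | COc1c(OC)c(O)c2c(=O)cc(-c3ccc(O)c(O)c3)oc2c1OC | target

**Step count**
Total steps: 8. Longest linear sequence: 8 steps (1 → 12).

**Steps most likely to fail**

**Step 6.**
- Methanol may be captured ipso at the methoxy-stabilised C6 in the first oxidation stage.
- Phenoxyl radicals may couple at C8.
- Methanol may add in conjugate fashion to the doubly activated C8a of the product and open ring C.
- Cathodic back-reduction of the product may waste charge.

The fallback uses known chemistry, sets out from 6 and comes back at 12. Electrophilic bromination of 6 with NBS in DMF at 0 °C should occur at C8, the only free and most activated position of ring A, and give 8-bromo-5,6,7-trimethoxy-3',4'-bis(benzyloxy)flavone F1. Ullmann-type methoxylation (NaOMe, CuBr, DMF/MeOH, 110 °C) should convert it into 5,6,7,8-tetramethoxy-3',4'-bis(benzyloxy)flavone F2. BCl3 with pentamethylbenzene, as in step 4, should then cleave the chelated C5 methyl ether and both benzyl ethers to give 12.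

**Step 7.**
- Acid may hydrolyse the ketal before electron transfer, which would lose the C8 methyl group.
- The C2=C3 bond of the pyranone may be over-reduced.

The fallback sets out from 11 and comes back at 10. It makes the hydrolysis deliberate. Aqueous oxalic acid in THF should give the 6,7-dimethoxyflavone-5,8-quinone 3',4'-dipivalate F3. Na2S2O4 in EtOAc/H2O should reduce it to 5,8-dihydroxy-6,7-dimethoxyflavone 3',4'-dipivalate F4. MeI (1.1 equiv) with K2CO3 in acetone under argon should methylate only the unchelated C8 hydroxyl and give 10.

**Step 4.**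
- Demethylation may run on to C6 once boron is anchored at the C5 oxygen.
- The C5 ether may be cleaved incompletely at low temperature.
- Escaping benzyl cations may C-benzylate ring A.

The fallback sets out from 6 and comes back at 9. It separates the two deprotections and removes the selectivity demand of step 5. Hydrogenolysis (H2, Pd/C, EtOAc/THF) should give 3',4'-dihydroxy-5,6,7-trimethoxyflavone F5. Exhaustive pivaloylation with 8 and Et3N should give 5,6,7-trimethoxyflavone 3',4'-dipivalate F6. A single chelation-directed demethylation with BCl3 (1.2 equiv, CH2Cl2, −20 °C) should then free only C5–OH and give 9.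

**Further compounds**
F1 | step 6 | 8-bromo-5,6,7-trimethoxy-3',4'-bis(benzyloxy)flavone | COc1c(Br)c2oc(-c3ccc(OCc4ccccc4)c(OCc4ccccc4)c3)cc(=O)c2c(OC)c1OC
F2 | step 6 | 5,6,7,8-tetramethoxy-3',4'-bis(benzyloxy)flavone | COc1c(OC)c2oc(-c3ccc(OCc4ccccc4)c(OCc4ccccc4)c3)cc(=O)c2c(OC)c1OC
F3 | step 7 | 6,7-dimethoxyflavone-5,8-quinone 3',4'-dipivalate | COC1=C(OC)C(=O)C2=C(C1=O)C(=O)C=C(c1ccc(OC(=O)C(C)(C)C)c(OC(=O)C(C)(C)C)c1)O2
F4 | step 7 | 5,8-dihydroxy-6,7-dimethoxyflavone 3',4'-dipivalate | COc1c(OC)c(O)c2c(=O)cc(-c3ccc(OC(=O)C(C)(C)C)c(OC(=O)C(C)(C)C)c3)oc2c1O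
F5 | step 4 | 3',4'-dihydroxy-5,6,7-trimethoxyflavone | COc1cc2oc(-c3ccc(O)c(O)c3)cc(=O)c2c(OC)c1OC
F6 | step 4 | 5,6,7-trimethoxyflavone 3',4'-dipivalate | COc1cc2oc(-c3ccc(OC(=O)C(C)(C)C)c(OC(=O)C(C)(C)C)c3)cc(=O)c2c(OC)c1OC
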